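I decided to compare these flasks on one clock instead of in hours. Chains are started by initiator and ended in pairs (termination), so I assumed the carrier level follows the root of the initiator. I call chain clock the hours times the root of the initiator charge over 10 mM, and the last east reading stood on it at 35.5 h.

| flask | starting material | reagent | initiator | remark | time |
|---|---|---|---|---|---|
| south-east | 1 M | 0.46 M | 10 mM | run made earlier |  |
| south | 1 M | 0.81 M | 10 mM | run made earlier |  |
| east | 1 M | 1.3 M | 14 mM | run made earlier |  |
| alpha | 1.0 M | 1.30 M | 10 mM |  | 2.5 d |
| gamma | 1.0 M | 0.600 M | 30 mM |  | 2.5 d |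

| run | time / h | product / % | starting material / % |
|---|---|---|---|
| south-east | 1.50 | 1.4 | 97.9 |
| south-east | 5.00 | 3.9 | 94.6 |
| south-east | 8.00 | 6.3 | 92.9 |
| south-east | 12.0 | 9.2 | 89.7 |
| south-east | 20.0 | 11.7 | 85.0 |
| south-east | 25.0 | 13.9 | 81.8 |
| south-east | 30.0 | 15.9 | 79.5 |
| south | 1.50 | 0.4 | 97.9 |
| south | 5.00 | 3.7 | 94.1 |
| south | 8.00 | 6.5 | 91.9 |
| south | 12.0 | 8.1 | 88.1 |
| south | 20.0 | 14.3 | 82.7 |
| south | 25.0 | 16.5 | 79.7 |
| south | 30.0 | 19.0 | 76.7 |
| east | 2.50 | 1.4 | 96.8 |
| east | 8.00 | 7.6 | 90.6 |
| east | 15.0 | 14.0 | 82.8 |
| east | 20.0 | 16.6 | 79.1 |
| east | 30.0 | 23.4 | 72.2 |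

(each reading ± 0.5 percentage points)

- in percentages every species weighs as the starting material in it: one ended chains B counts as two
- for by-product the crystals are counted in
- as a solid, counted per litre of solution: crystals
- steps under discussion: initiator -> 2 initiating radical; starting material + initiating radical -> capped initiator + first chain carrier; reagent + first chain carrier <-> product + second chain carrier; starting material + second chain carrier -> by-product + first chain carrier; 2 second chain carrier -> ended chains A; 2 first chain carrier -> ended chains B; starting material <-> dormant form; crystals <-> by-product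

- which one finishes higher in amount of product, in percent of the starting material charged ("neither" within 2 percentage points) (alpha / gamma / neither)
- amount of product at the end, in percent of the starting material charged, alpha
- amount of product at the end, in percent of the starting material charged, gamma

Alpha has the reagent charge of east, and its clock ends at 60 h. Over its second half, east gained 0.00530 h⁻¹ of the charge per clock hour, so a straight line gave alpha 36.4 %.

That line was the weak link, so I reforged it. By the readings, the second half of east gave 0.671 of the product the first gave, and the stretch left to alpha lies 1.19 such halves later. Bending the slope by that factor gave alpha 31.5 %.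

Gamma's clock ends at 104 h, and the same bend carried that far gave 38.2 %. But gamma spends reagent one for one with product, which on my estimate takes it through the south-east charge, and at equal initiator the last south-east reading was 0.837 of the last south reading. So I took 32.0 % for gamma, a gap smaller than the margin, and committed to neither.

The forecast said gamma, with 32 % for alpha and 39 % for gamma, adding that “reversal may bite”.

The flasks gave neither: 32.1 % for alpha and 31.6 % for gamma, which is 7.4 percentage points below the forecast for gamma.

    initiator → 2 initiating radical (k = 1.45 × 10⁻⁶ s⁻¹)
    starting material + initiating radical → capped initiator + first chain carrier (k = 31900 M⁻¹ s⁻¹)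
    reagent + first chain carrier ⇌ product + second chain carrier (K = 0.193, k = 3980 M⁻¹ s⁻¹)
    starting material + second chain carrier → by-product + first chain carrier (k = 578 M⁻¹ s⁻¹)
    2 second chain carrier → ended chains A (k = 8.00 × 10⁸ M⁻¹ s⁻¹)
    2 first chain carrier → ended chains B (k = 3.70 × 10⁸ M⁻¹ s⁻¹)
    starting material ⇌ dormant form (K = 0.290, k = 5.33 × 10⁻⁷ s⁻¹)
    crystals ⇌ by-product, rate k8*(cs8 - [by-product]) while solid is left; crystals form when [by-product] > cs8 (solubility = 49.0 mM, k = 6.76 × 10⁻⁴ s⁻¹)

At 1.25 d gamma led with 23.6 % of product against 20.6 % for alpha, while gamma had 60.6 % of its reagent charge left and alpha 84.2 % of its own. By the end gamma had 47.4 % and alpha 75.3 %, and gamma, its clock at 2.93 times the east mark, stood level within the margin.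

A neighbour, alpha with 0.0040 M of initiator, ends at 37.9 h on the clock, later than the east mark, so the east reading plus its slope gives 24.7 %. The computed flask gives 23.4 %.

The data were generated by integration on assumed constants; scatter was added.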